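## Retrosynthetic overview

1. The last step removes four phenolic TBS ethers with buffered fluoride. Before that, a C2-symmetric terphenyl catechol is esterified twice with (2Z,4S,5S)-4,5-epoxyhex-2-enoic acid.
2. The acid comes from its methyl ester by carboxylesterase (hydrolase class) hydrolysis at neutral pH. The ester comes from Still–Gennari Z-olefination of an epoxy aldehyde, made by catalytic Sharpless epoxidation of achiral crotyl alcohol, which sets both stereocentres.
3. The catechol comes from hydrogenolysis of two benzyl ethers. The other four phenols are switched from MOM to TBS after a twofold Suzuki coupling on 1,2-bis(benzyloxy)-3,6-dibromo-4,5-bis(methoxymethoxy)benzene.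
4. The dibromide comes from 3,4-bis(benzyloxy)benzaldehyde by Baeyer–Villiger, ortho-formylation, Dakin, MOM protection and bromination, so the two oxygen pairs are distinguished from the start.
5. Ring order: the oxirane is the only ring made (step 1, used twice). The three benzene rings are bought and joined in step 11.

Assumption: twofold and fourfold reactions at equivalent sites are written as one step, and their partly reacted stages are not numbered.

## Fragment 1: the acid

Step 1
Reactants: 1 (E)-but-2-en-1-ol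
Product: 3 [(2S,3S)-3-methyloxiran-2-yl]methyl 4-nitrobenzoate, via epoxy alcohol 2 (not isolated)
Conditions: Ti(OiPr)4 (5 mol %), L-(+)-diisopropyl tartrate (6 mol %), t-BuOOH (1.5 equiv), 4 Å MS, CH2Cl2, −20 °C; P(OMe)3; then Et3N, 4-nitrobenzoyl chloride, 0 °C; recrystallise to ≥98% ee
Reagents that add atoms: tert-butyl hydroperoxide CC(C)(C)OO; 4-nitrobenzoyl chloride O=C(Cl)c1ccc(cc1)[N+](=O)[O-]
Why: In this catalytic Sharpless asymmetric epoxidation the tetravalent titanium/L-(+)-tartrate complex delivers oxygen to one face of the E-allylic alcohol and sets both stereocentres as (2S,3S), while in situ acylation gives a crystalline ester whose recrystallisation removes the minor enantiomer and any cis-derived isomer.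

Step 2
Reactants: 3 [(2S,3S)-3-methyloxiran-2-yl]methyl 4-nitrobenzoate
Product: 2 [(2S,3S)-3-methyloxiran-2-yl]methanol
Conditions: K2CO3 (0.2 equiv), MeOH, 0 °C; silica plug, careful concentration
Reagents that add atoms: none
Why: In this Zemplén-type transesterification catalytic methoxide attacks only the activated aroyl carbonyl, and at 0 °C neither Payne rearrangement nor epoxide opening competes, so both stereocentres are kept.

Step 3
Reactants: 2 [(2S,3S)-3-methyloxiran-2-yl]methanol
Product: 4 (2R,3S)-3-methyloxirane-2-carbaldehyde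
Conditions: Dess–Martin periodinane (1.2 equiv), CH2Cl2, 0 °C to rt; pentane, filtration through silica/solid K2CO3; kept as a dried, NMR-titrated solution
Reagents that add atoms: none
Why: The Dess–Martin oxidation is water-free and stops at the aldehyde, and the oxirane C–H does not enolise, so nothing epimerises (the change from S to R at C2 is only a CIP priority change).

Step 4
Reactants: 4 (2R,3S)-3-methyloxirane-2-carbaldehyde; 5 methyl 2-[bis(2,2,2-trifluoroethoxy)phosphoryl]acetate
Product: 6 methyl (2Z)-3-[(2S,3S)-3-methyloxiran-2-yl]prop-2-enoate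
Conditions: KN(SiMe3)2, 18-crown-6, THF, −78 °C; chromatography removes the minor E isomer
Reagents that add atoms: 5 methyl 2-[bis(2,2,2-trifluoroethoxy)phosphoryl]acetate COC(=O)CP(=O)(OCC(F)(F)F)OCC(F)(F)F
Why: In the Still–Gennari olefination the electron-poor phosphonate with a dissociated potassium counter-ion eliminates fast from the kinetic adduct and gives the Z-enoate, and the epoxide stereocentres are spectators.

Step 5
Reactants: 6 methyl (2Z)-3-[(2S,3S)-3-methyloxiran-2-yl]prop-2-enoate
Product: 7 (2Z)-3-[(2S,3S)-3-methyloxiran-2-yl]prop-2-enoic acid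
Conditions: pig liver esterase (carboxylesterase, hydrolase class, EC 3.1.1.1), 0.5 M KH2PO4/K2HPO4 buffer pH 7.4, 5% acetone, 25 °C; then 0 °C, citric acid to pH 3.5, fast EtOAc extraction; used the same day as a cold CH2Cl2 solution
Reagents that add atoms: water O
Why: The serine hydrolase forms an acyl-enzyme from the unhindered methyl ester and water releases the acid at neutral pH, which avoids the Z/E isomerisation, epoxide opening and lactonisation that hydroxide or acid hydrolysis would cause, and no stereocentre is touched.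

## Fragment 2: the terphenyl catechol

Step 6
Reactants: 8 3,4-bis(benzyloxy)benzaldehyde
Product: 10 3,4-bis(benzyloxy)phenol, via aryl formate 9 (not isolated)
Conditions: mCPBA (1.3 equiv), CH2Cl2, rt; then K2CO3 (0.2 equiv), MeOH, rt
Reagents that add atoms: 3-chloroperoxybenzoic acid OOC(=O)c1cccc(Cl)c1
Why: In this Baeyer–Villiger oxidation the electron-rich aryl group migrates in preference to hydrogen, and the resulting formate is removed by mild methanolysis.

Step 7
Reactants: 10 3,4-bis(benzyloxy)phenol
Product: 11 4,5-bis(benzyloxy)-2-hydroxybenzaldehyde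
Conditions: MgCl2, Et3N, (CH2O)n, MeCN, reflux; 1 M HCl work-up
Reagents that add atoms: paraformaldehyde (as formaldehyde) C=O
Why: In the Casnati–Skattebøl ortho-formylation the magnesium phenoxide delivers formaldehyde only ortho to oxygen, at the unhindered C6, and a second formaldehyde accepts hydride to give the aldehyde.

Step 8
Reactants: 11 4,5-bis(benzyloxy)-2-hydroxybenzaldehyde
Product: 13 4,5-bis(benzyloxy)benzene-1,2-diol, via aryl formate 12 (not isolated)
Conditions: H2O2 (30%, 1.1 equiv), NaOH, THF/H2O, 0 °C to rt, N2; prompt acidification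
Reagents that add atoms: hydrogen peroxide OO
Why: In the Dakin oxidation hydroperoxide adds to the ortho-hydroxy aldehyde, the aryl group migrates to oxygen, and the formate is saponified in the same pot to give the catechol.

Step 9
Reactants: 13 4,5-bis(benzyloxy)benzene-1,2-diol
Product: 14 1,2-bis(benzyloxy)-4,5-bis(methoxymethoxy)benzene
Conditions: MOMCl (3 equiv), iPr2NEt (4 equiv), CH2Cl2, 0 °C to rt, N2
Reagents that add atoms: chloromethyl methyl ether COCCl
Why: O-Alkylation of both phenols gives a pair of acetals that is orthogonal to the benzyl pair, which fixes the distinction between the two oxygen pairs.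

Step 10
Reactants: 14 1,2-bis(benzyloxy)-4,5-bis(methoxymethoxy)benzene
Product: 15 1,2-bis(benzyloxy)-3,6-dibromo-4,5-bis(methoxymethoxy)benzene
Conditions: NBS (2.2 equiv), dry MeCN, 0 °C to rt, dark
Reagents that add atoms: N-bromosuccinimide O=C1CCC(=O)N1Br
Why: In this electrophilic aromatic bromination only two C–H positions remain on the strongly activated tetraalkoxy ring, and NBS in acetonitrile releases no acid, so the MOM and benzyl groups survive.

Step 11
Reactants: 15 1,2-bis(benzyloxy)-3,6-dibromo-4,5-bis(methoxymethoxy)benzene; 16 [4-(methoxymethoxy)phenyl]boronic acid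
Product: 17 2',3'-bis(benzyloxy)-4,4'',5',6'-tetrakis(methoxymethoxy)-1,1':4',1''-terphenyl
Conditions: 16 (3 equiv), Pd(OAc)2 (5 mol %), SPhos (10 mol %), K3PO4 (5 equiv), toluene/H2O 10:1, 100 °C
Reagents that add atoms: 16 [4-(methoxymethoxy)phenyl]boronic acid COCOc1ccc(cc1)B(O)O
Why: In this twofold Suzuki–Miyaura coupling the bulky, electron-rich SPhos lets zerovalent palladium insert into the electron-rich, doubly ortho-alkoxylated C–Br bonds, and all the ethers are inert to phosphate base.

Step 12
Reactants: 17 2',3'-bis(benzyloxy)-4,4'',5',6'-tetrakis(methoxymethoxy)-1,1':4',1''-terphenyl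
Product: 18 4,5-bis(benzyloxy)-3,6-bis(4-hydroxyphenyl)benzene-1,2-diol
Conditions: HCl (cat.), MeOH/THF 1:1, 45 °C, Ar
Reagents that add atoms: none
Why: Acid-catalysed acetal exchange with methanol removes all four MOM groups, benzyl ethers are stable to it, and the acidic medium protects the new catechol from air oxidation.

Step 13
Reactants: 18 4,5-bis(benzyloxy)-3,6-bis(4-hydroxyphenyl)benzene-1,2-diol
Product: 19 2',3'-bis(benzyloxy)-4,4'',5',6'-tetrakis(tert-butyldimethylsilyloxy)-1,1':4',1''-terphenyl
Conditions: TBSOTf (6 equiv), 2,6-lutidine (8 equiv), CH2Cl2, 0 °C to rt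
Reagents that add atoms: tert-butyldimethylsilyl triflate CC(C)(C)[Si](C)(C)OS(=O)(=O)C(F)(F)F
Why: The highly electrophilic silyl triflate also silylates the two flanked central phenols and installs the only protecting group that can later be removed without harming aryl esters, Z-alkenes or epoxides.

Step 14
Reactants: 19 2',3'-bis(benzyloxy)-4,4'',5',6'-tetrakis(tert-butyldimethylsilyloxy)-1,1':4',1''-terphenyl
Product: 20 4,5-bis(tert-butyldimethylsilyloxy)-3,6-bis[4-(tert-butyldimethylsilyloxy)phenyl]benzene-1,2-diol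
Conditions: H2 (1 atm), Pd/C (10 wt %), EtOAc, rt; handled under Ar and used at once
Reagents that add atoms: none
Why: Neutral hydrogenolysis in ethyl acetate cleaves the two aryl benzyl ethers, leaves the aryl silyl ethers intact, and exposes only the oxygen pair that is to be acylated.

## Union and end game

Step 15
Reactants: 20 4,5-bis(tert-butyldimethylsilyloxy)-3,6-bis[4-(tert-butyldimethylsilyloxy)phenyl]benzene-1,2-diol; 7 (2Z)-3-[(2S,3S)-3-methyloxiran-2-yl]prop-2-enoic acid
Product: 21 4,5-bis(tert-butyldimethylsilyloxy)-3,6-bis[4-(tert-butyldimethylsilyloxy)phenyl]benzene-1,2-diyl bis{(2Z)-3-[(2S,3S)-3-methyloxiran-2-yl]prop-2-enoate}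
Conditions: 7 (3.0 equiv), N,N'-diisopropylcarbodiimide (3.2 equiv), DMAP (0.2 equiv), CH2Cl2, −20 to 0 °C, Ar, dark
Reagents that add atoms: 7 (2Z)-3-[(2S,3S)-3-methyloxiran-2-yl]prop-2-enoic acid C[C@@H]1O[C@H]1/C=C\C(=O)O
Why: In this twofold Steglich esterification the acidic catechol hydroxyls trap the acylpyridinium quickly, low temperature and substoichiometric DMAP preserve the Z geometry, and no stereocentre is touched; using two units of ≥98% ee acid leaves about 2% of a diastereomer (one acyl unit of opposite configuration) to be removed by chromatography and a negligible amount of the enantiomer.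

Step 16
Reactants: 21 4,5-bis(tert-butyldimethylsilyloxy)-3,6-bis[4-(tert-butyldimethylsilyloxy)phenyl]benzene-1,2-diyl bis{(2Z)-3-[(2S,3S)-3-methyloxiran-2-yl]prop-2-enoate}
Product: 22 4,5-dihydroxy-3,6-bis(4-hydroxyphenyl)benzene-1,2-diyl bis{(2Z)-3-[(2S,3S)-3-methyloxiran-2-yl]prop-2-enoate} (target)
Conditions: Bu4NF (4.6 equiv) premixed with AcOH (7 equiv), THF, 0 °C, 30–60 min, Ar; degassed pH 5 buffer work-up; Sephadex LH-20
Reagents that add atoms: none
Why: In this fluoride desilylation aryl silyl ethers fall within minutes, and acetic acid protonates each phenoxide as it forms, so the aryl esters (which have no neighbouring free OH to migrate to), the Z-alkenes and the ester-deactivated vinyl epoxides all stay intact.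

## Compound list

1 | (E)-but-2-en-1-ol | C/C=C/CO | starting material
2 | [(2S,3S)-3-methyloxiran-2-yl]methanol | C[C@@H]1O[C@H]1CO | intermediate
3 | [(2S,3S)-3-methyloxiran-2-yl]methyl 4-nitrobenzoate | C[C@@H]1O[C@H]1COC(=O)c1ccc(cc1)[N+](=O)[O-] | intermediate
4 | (2R,3S)-3-methyloxirane-2-carbaldehyde | C[C@@H]1O[C@H]1C=O | intermediate
5 | methyl 2-[bis(2,2,2-trifluoroethoxy)phosphoryl]acetate | COC(=O)CP(=O)(OCC(F)(F)F)OCC(F)(F)F | starting material
6 | methyl (2Z)-3-[(2S,3S)-3-methyloxiran-2-yl]prop-2-enoate | C[C@@H]1O[C@H]1/C=C\C(=O)OC | intermediate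
7 | (2Z)-3-[(2S,3S)-3-methyloxiran-2-yl]prop-2-enoic acid | C[C@@H]1O[C@H]1/C=C\C(=O)O | intermediate
8 | 3,4-bis(benzyloxy)benzaldehyde | O=Cc1ccc(OCc2ccccc2)c(OCc2ccccc2)c1 | starting material
9 | 3,4-bis(benzyloxy)phenyl formate | O=COc1ccc(OCc2ccccc2)c(OCc2ccccc2)c1 | intermediate
10 | 3,4-bis(benzyloxy)phenol | Oc1ccc(OCc2ccccc2)c(OCc2ccccc2)c1 | intermediate
11 | 4,5-bis(benzyloxy)-2-hydroxybenzaldehyde | O=Cc1cc(OCc2ccccc2)c(OCc2ccccc2)cc1O | intermediate
12 | 4,5-bis(benzyloxy)-2-hydroxyphenyl formate | O=COc1cc(OCc2ccccc2)c(OCc2ccccc2)cc1O | intermediate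
13 | 4,5-bis(benzyloxy)benzene-1,2-diol | Oc1cc(OCc2ccccc2)c(OCc2ccccc2)cc1O | intermediate
14 | 1,2-bis(benzyloxy)-4,5-bis(methoxymethoxy)benzene | COCOc1cc(OCc2ccccc2)c(OCc2ccccc2)cc1OCOC | intermediate
15 | 1,2-bis(benzyloxy)-3,6-dibromo-4,5-bis(methoxymethoxy)benzene | COCOc1c(Br)c(OCc2ccccc2)c(OCc2ccccc2)c(Br)c1OCOC | intermediate
16 | [4-(methoxymethoxy)phenyl]boronic acid | COCOc1ccc(cc1)B(O)O | starting material
17 | 2',3'-bis(benzyloxy)-4,4'',5',6'-tetrakis(methoxymethoxy)-1,1':4',1''-terphenyl | COCOc1ccc(cc1)-c1c(OCOC)c(OCOC)c(-c2ccc(OCOC)cc2)c(OCc2ccccc2)c1OCc1ccccc1 | intermediate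
18 | 4,5-bis(benzyloxy)-3,6-bis(4-hydroxyphenyl)benzene-1,2-diol | Oc1ccc(cc1)-c1c(O)c(O)c(-c2ccc(O)cc2)c(OCc2ccccc2)c1OCc1ccccc1 | intermediate
19 | 2',3'-bis(benzyloxy)-4,4'',5',6'-tetrakis(tert-butyldimethylsilyloxy)-1,1':4',1''-terphenyl | c1ccccc1COc1c(OCc2ccccc2)c(-c2ccc(O[Si](C)(C)C(C)(C)C)cc2)c(O[Si](C)(C)C(C)(C)C)c(O[Si](C)(C)C(C)(C)C)c1-c1ccc(O[Si](C)(C)C(C)(C)C)cc1 | intermediate
20 | 4,5-bis(tert-butyldimethylsilyloxy)-3,6-bis[4-(tert-butyldimethylsilyloxy)phenyl]benzene-1,2-diol | Oc1c(O)c(-c2ccc(O[Si](C)(C)C(C)(C)C)cc2)c(O[Si](C)(C)C(C)(C)C)c(O[Si](C)(C)C(C)(C)C)c1-c1ccc(O[Si](C)(C)C(C)(C)C)cc1 | intermediate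
21 | tetra-TBS ether of the target: benzene-1,2-diyl bis{(2Z)-3-[(2S,3S)-3-methyloxiran-2-yl]prop-2-enoate} carrying OTBS at C4 and C5 and 4-(TBSO)phenyl at C3 and C6 | C[C@@H]1O[C@H]1/C=C\C(=O)Oc1c(OC(=O)/C=C\[C@@H]2O[C@H]2C)c(-c2ccc(O[Si](C)(C)C(C)(C)C)cc2)c(O[Si](C)(C)C(C)(C)C)c(O[Si](C)(C)C(C)(C)C)c1-c1ccc(O[Si](C)(C)C(C)(C)C)cc1 | intermediate
22 | 4,5-dihydroxy-3,6-bis(4-hydroxyphenyl)benzene-1,2-diyl bis{(2Z)-3-[(2S,3S)-3-methyloxiran-2-yl]prop-2-enoate} | C[C@@H]1O[C@H]1/C=C\C(=O)Oc1c(OC(=O)/C=C\[C@@H]2O[C@H]2C)c(-c2ccc(O)cc2)c(O)c(O)c1-c1ccc(O)cc1 | target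

## Count and risks

Total step count: 16. Longest linear sequence: 11 steps (steps 6 to 16). The acid branch is 5 steps (steps 1 to 5) and joins at step 15.

**Risk 1, step 15.**
- How it can fail: reversible conjugate addition of DMAP can erode the Z geometry, acid 7 can lactonise onto its own epoxide before it is captured, and the second, more hindered acylation can stall.
- Route of the fallback: it sets out from aldehyde 4 (with catechol 20) and comes back at 21. It moves the creation of the Z-alkene to after the ester bonds are made.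
- Chemistry: aldehyde 4 is treated with CBr4, PPh3 and Et3N in CH2Cl2 at −20 °C to give (2S,3S)-2-(2,2-dibromoethenyl)-3-methyloxirane F1. Treatment with n-BuLi (2.1 equiv) in THF at −78 °C and then dry CO2 in the same flask gives 3-[(2S,3S)-3-methyloxiran-2-yl]prop-2-ynoic acid F2. This acid has no alkene geometry to lose, and its linear shape keeps the carboxyl away from the epoxide.
- Return to the route: carbodiimide coupling with 20 (a routine way to make aryl alkynoates) gives the tetra-TBS terphenyl bis(alkynoate) F3. Twofold syn semihydrogenation then gives 21 (H2, Pd/CaCO3 poisoned with Pb(OAc)2, quinoline, EtOAc, 0 °C, stopped at two equivalents of H2).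

**Risk 2, step 16.**
- How it can fail: fluoride, acetate or a transient phenoxide can cleave or scramble the aryl esters, and the free tetraphenol oxidises easily whenever it meets base.
- Route of the fallback: it sets out from tetraphenol 18 and comes back at 22. It replaces the fluoride-labile groups with acetals that leave by mild acid-catalysed exchange, so the final step contains no nucleophile and no base.
- Chemistry: 18 with ethyl vinyl ether and catalytic pyridinium tosylate in CH2Cl2 gives the tetrakis(1-ethoxyethyl) ether of 18 F4. Hydrogenolysis (H2, Pd/C, EtOAc, a little solid K2CO3) gives the tetrakis(1-ethoxyethyl)-protected catechol F5. Esterification with 7 as in step 15 gives the tetrakis(1-ethoxyethyl)-protected bis(ester) F6.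
- Return to the route: catalytic pyridinium tosylate in EtOH/THF at rt under Ar releases 22. Epoxides and aryl esters normally tolerate these conditions.

**Risk 3, step 11.**
- How it can fail: both C–Br bonds are electron-rich and flanked by two alkoxy groups. Slow oxidative addition, protodebromination and protodeboronation of 16 can leave mono-coupled material.
- Route of the fallback: it sets out from dibromide 15 and comes back at 17. It replaces the boron/base manifold with a base-free Negishi coupling that uses a more reactive nucleophile.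
- Chemistry: purchased 1-bromo-4-(methoxymethoxy)benzene is lithiated (n-BuLi, THF, −78 °C) and transmetalated with ZnCl2 to give chloro[4-(methoxymethoxy)phenyl]zinc F7. This couples twice with 15 under Pd2(dba)3/RuPhos in THF at 65 °C to give 17.

Further compounds
F1 | step 15 | (2S,3S)-2-(2,2-dibromoethenyl)-3-methyloxirane | C[C@@H]1O[C@H]1C=C(Br)Br
F2 | step 15 | 3-[(2S,3S)-3-methyloxiran-2-yl]prop-2-ynoic acid | C[C@@H]1O[C@H]1C#CC(=O)O
F3 | step 15 | tetra-TBS terphenyl bis(alkynoate): 4,5-bis(TBSO)-3,6-bis[4-(TBSO)phenyl]benzene-1,2-diyl bis{3-[(2S,3S)-3-methyloxiran-2-yl]prop-2-ynoate} | C[C@@H]1O[C@H]1C#CC(=O)Oc1c(OC(=O)C#C[C@@H]2O[C@H]2C)c(-c2ccc(O[Si](C)(C)C(C)(C)C)cc2)c(O[Si](C)(C)C(C)(C)C)c(O[Si](C)(C)C(C)(C)C)c1-c1ccc(O[Si](C)(C)C(C)(C)C)cc1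
F4 | step 16 | tetrakis(1-ethoxyethyl) ether of 18 (mixture of acetal epimers, acetal centres undefined) | CCOC(C)Oc1ccc(cc1)-c1c(OC(C)OCC)c(OC(C)OCC)c(-c2ccc(OC(C)OCC)cc2)c(OCc2ccccc2)c1OCc1ccccc1
F5 | step 16 | tetrakis(1-ethoxyethyl)-protected catechol: 4,5-bis(1-ethoxyethoxy)-3,6-bis[4-(1-ethoxyethoxy)phenyl]benzene-1,2-diol (acetal centres undefined) | CCOC(C)Oc1ccc(cc1)-c1c(OC(C)OCC)c(OC(C)OCC)c(-c2ccc(OC(C)OCC)cc2)c(O)c1O
F6 | step 16 | tetrakis(1-ethoxyethyl)-protected bis(ester): tetrakis(1-ethoxyethyl) ether of 22 (acetal centres undefined) | C[C@@H]1O[C@H]1/C=C\C(=O)Oc1c(OC(=O)/C=C\[C@@H]2O[C@H]2C)c(-c2ccc(OC(C)OCC)cc2)c(OC(C)OCC)c(OC(C)OCC)c1-c1ccc(OC(C)OCC)cc1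
F7 | step 11 | chloro[4-(methoxymethoxy)phenyl]zinc | COCOc1ccc([Zn]Cl)cc1
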